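**Plan**

- Retrosynthesis: the six C–Br bonds at C3, C4, C5, C3', C4' and C5' are cut first, then two temporary N-vinyl bonds, and last, in each ring, C3–C4 and N1–C5.
- Enabling feature: the chain C3–C2–C2'–C3' with N1 on C2 and N1' on C2' is the skeleton of butane-2,3-dione dioxime. Each C4–C5 and C4'–C5' pair is one acetylene, and the inter-ring bond C2–C2' is already present in the dioxime.
- Forward: both pyrrole rings are closed in one vessel from the dioxime and acetylene in KOH/DMSO (step 1). The N-vinyl groups that this medium installs are removed (step 2), and all six ring carbons are brominated (step 3).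
- Stereochemistry: the target has no stereocentre, and the E,E geometry of the dioxime is consumed in the ring closure, so nothing has to be set.

Key step: step 1

Remark: with acetylene under pressure in KOH/DMSO a newly formed pyrrole N–H is expected to be vinylated, so the annulation is run on purpose to the N,N'-divinyl bipyrrole as a single end point and the vinyl groups are treated as temporary N-substituents.

**Route**

Step 1
Reactants: 1 dimethylglyoxime; 2 acetylene
Product: 5 1,1'-divinyl-1H,1'H-2,2'-bipyrrole, via butane-2,3-dione bis(O-vinyl oxime) 3 (not isolated), via 1-vinyl-2,2'-bipyrrole 4 (not isolated)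
Conditions: HC≡CH (12 atm initial, excess), KOH (2 equiv), DMSO, 70 °C then 120 °C, steel autoclave
Reagents that add atoms: acetylene, C#C
Why: At 70 °C each oximate adds to acetylene to give the bis(O-vinyl oxime) 3, so that both oxime oxygens are capped before furazan closure or fragmentation can compete; at 120 °C each arm tautomerises to the N-alkenyl-O-vinylhydroxylamine, undergoes a [3,3] sigmatropic shift that breaks N–O and forms C3–C4 (C3'–C4'), and the resulting imino aldehyde condenses to form N1–C5 (N1'–C5'). The closest known reaction type is the Trofimov pyrrole synthesis from ketoximes and acetylene in KOH/DMSO, its twofold use on a vicinal dioxime being the least secure element of the route. Each of the two pyrrole rings closes by 5-exo-trig attack of the imine nitrogen on the aldehyde carbon, followed by loss of water and a shift from the 3H- to the 1H-pyrrole. No stereocentre is formed. The step needs a single direction for the [3,3] shift, and this is secured because each oxime carbon has α-hydrogens only on its methyl group, the other neighbour being the second oxime carbon (later the pyrrole C2). Each ring N–H is then vinylated by the excess acetylene in the same superbase, through 4, which is driven to completion so that 5 is obtained instead of a mixture of N–H and N-vinyl bipyrroles.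

Step 2
Reactants: 5 1,1'-divinyl-1H,1'H-2,2'-bipyrrole
Product: 7 1H,1'H-2,2'-bipyrrole, via bis(acetoxymercurio) hemiaminal 6 (not isolated)
Conditions: Hg(OAc)2 (2.1 equiv), MeCN–H2O, 0 °C to rt; then NaBH4, aq NaOH, 0 °C
Reagents that add atoms: none
Why: Oxymercuration–demercuration, in which divalent mercury adds to the terminal carbon of each enamine-like N-vinyl group and water to the nitrogen-bearing carbon, and the hemiaminal 6 collapses in the basic borohydride work-up to the pyrrole N–H while the mercurated acetaldehyde is reduced to mercury metal and ethanol, any ring C–Hg bond being returned to C–H by the same hydride.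

Step 3
Reactants: 7 1H,1'H-2,2'-bipyrrole; 8 N-bromosuccinimide
Product: 9 3,3',4,4',5,5'-hexabromo-1H,1'H-2,2'-bipyrrole
Conditions: NBS (6.2 equiv), THF, −78 °C to rt, dark, Ar
Reagents that add atoms: N-bromosuccinimide, O=C1CCC(=O)N1Br
Why: Sixfold electrophilic aromatic substitution of the π-excessive pyrrole rings, first at the free α-positions C5 and C5' and then at the β-positions C3, C3', C4 and C4', in which every remaining C–H is brominated so that no regiochemical choice arises and the low starting temperature holds back oxidative coupling of the electron-rich bipyrrole.

**Compound list**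

1 | dimethylglyoxime, (2E,3E)-butane-2,3-dione dioxime | C/C(=N\O)/C(=N/O)/C | starting material
2 | acetylene (ethyne) | C#C | starting material
3 | (2E,3E)-butane-2,3-dione bis(O-vinyl oxime) | C/C(=N\OC=C)/C(=N/OC=C)/C | intermediate
4 | 1-vinyl-1H,1'H-2,2'-bipyrrole | C=Cn1cccc1-c1ccc[nH]1 | intermediate
5 | 1,1'-divinyl-1H,1'H-2,2'-bipyrrole | C=Cn1cccc1-c1cccn1C=C | intermediate
6 | 1,1'-bis[2-(acetoxymercurio)-1-hydroxyethyl]-2,2'-bipyrrole, mixture of diastereomers at the two hemiaminal carbons | CC(=O)O[Hg]CC(O)n1cccc1-c1cccn1C(O)C[Hg]OC(C)=O | intermediate
7 | 1H,1'H-2,2'-bipyrrole | c1c[nH]c(-c2ccc[nH]2)c1 | intermediate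
8 | N-bromosuccinimide | O=C1CCC(=O)N1Br | starting material
9 | 3,3',4,4',5,5'-hexabromo-1H,1'H-2,2'-bipyrrole | Brc1[nH]c(-c2[nH]c(Br)c(Br)c2Br)c(Br)c1Br | target

**Count and risks**

Total step count: 3. Longest linear sequence: 3 steps (1 → 5 → 7 → 9).

Steps most likely to fail, in order of risk:

Step 1. In hot superbase the dioxime may be lost to dehydrative furazan closure, fragmentation and tar formation before both oxygens are vinylated, or the cascade may stop after the first annulation. The fallback sets out from 1 and replaces superbase and free acetylene by an activated alkyne under neutral conditions.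
- Dimethyl acetylenedicarboxylate with catalytic 1,4-diazabicyclo[2.2.2]octane in CH2Cl2 at room temperature should add both oxime oxygens and give the bis(O-vinyl oxime) tetraester F1. Its enol ether geometry is not controlled and does not matter.
- Heating F1 in toluene at about 170 °C should bring about the same twofold [3,3] shift and condensation and give tetramethyl 1H,1'H-2,2'-bipyrrole-4,4',5,5'-tetracarboxylate F2.
- Saponification with KOH in aqueous ethylene glycol gives the tetracarboxylic acid F3, which on further heating in the same alkaline medium at 170–190 °C should lose its four carboxyl groups.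
- The fallback comes back to the route at 7 and makes step 2 unnecessary.

Step 2. Electrophilic mercuration of the pyrrole carbons may compete with addition to the vinyl groups and leave carbon–mercury bonds that the hydride work-up does not reduce cleanly, or the N–H bipyrrole may be oxidised by air during work-up. The fallback sets out from 1 and avoids N-vinylation altogether by separating the two stages of the annulation.
- With KOH in DMSO at 60–70 °C, acetylene under pressure and a short contact time, the reaction is stopped at the O-vinyl stage and 3 is isolated by quenching into cold water and extraction.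
- 3 is then heated in DMSO with a little KOH at 110–120 °C under argon with no acetylene present, so that the rings close by the same [3,3] shift and condensation while nothing can vinylate the N–H.
- The fallback comes back at 7 and makes no compound outside the list (entry F0).

Step 3. Oxidative oligomerisation and N-bromination of the free N–H bipyrrole may outrun substitution at carbon, or the reaction may stall before the last β-positions are filled. The fallback sets out from 7 and brominates an N-protected bipyrrole.
- NaH and 2-(trimethylsilyl)ethoxymethyl chloride in DMF at 0 °C give 1,1'-bis{[2-(trimethylsilyl)ethoxy]methyl}-2,2'-bipyrrole F4.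
- N-bromosuccinimide (6 equiv) in THF from −78 °C to room temperature should give 3,3',4,4',5,5'-hexabromo-1,1'-bis{[2-(trimethylsilyl)ethoxy]methyl}-2,2'-bipyrrole F5. N-Alkyl 2,2'-bipyrroles are twisted about the inter-ring bond and behave as two separate N-alkylpyrroles, a class for which perbromination with this reagent is well precedented.
- Bu4NF with ethylenediamine in THF at reflux removes both N-substituents, which is eased by the six electron-withdrawing bromines, and the fallback comes back at 9.

**Further compounds**

F1 | step 1 | tetramethyl 2,2'-{[(2E,3E)-butane-2,3-diylidene]bis(azanylylideneoxy)}bis(but-2-enedioate), enol ether geometry undefined | C/C(=N\OC(=CC(=O)OC)C(=O)OC)/C(=N/OC(=CC(=O)OC)C(=O)OC)/C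
F2 | step 1 | tetramethyl 1H,1'H-2,2'-bipyrrole-4,4',5,5'-tetracarboxylate | COC(=O)c1cc(-c2cc(C(=O)OC)c(C(=O)OC)[nH]2)[nH]c1C(=O)OC
F3 | step 1 | 1H,1'H-2,2'-bipyrrole-4,4',5,5'-tetracarboxylic acid | OC(=O)c1cc(-c2cc(C(=O)O)c(C(=O)O)[nH]2)[nH]c1C(=O)O
F0 | step 2 | none | none
F4 | step 3 | 1,1'-bis{[2-(trimethylsilyl)ethoxy]methyl}-2,2'-bipyrrole | C[Si](C)(C)CCOCn1cccc1-c1cccn1COCC[Si](C)(C)C
F5 | step 3 | 3,3',4,4',5,5'-hexabromo-1,1'-bis{[2-(trimethylsilyl)ethoxy]methyl}-2,2'-bipyrrole, racemic about the hindered inter-ring axis | C[Si](C)(C)CCOCn1c(Br)c(Br)c(Br)c1-c1c(Br)c(Br)c(Br)n1COCC[Si](C)(C)C
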